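Every exchange takes up one incoming ligand and frees one leaving ligand, so the charge of incoming ligand is a budget of exchanges, and each complex with two exchanged costs two of them.

| flask | starting complex | incoming ligand | leaving ligand | remark | time |
|---|---|---|---|---|---|
| grey | 1 M | 0.70 equiv | 2 equiv | run made earlier |  |
| teal | 1 M | 1.1 equiv | 2 equiv | run made earlier |  |
| amber | 0.50 M | 0.50 equiv | 2 equiv | run made earlier |  |
| flask | 1.0 M | 0.500 equiv | 2.00 equiv |  | 4.0 h |

| run | time / h | complex with two exchanged / % | starting complex / % |
|---|---|---|---|
| grey | 0.333 | 19.6 | 57.7 |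
| grey | 0.500 | 20.9 | 56.0 |
| grey | 0.667 | 21.3 | 55.0 |
| grey | 1.00 | 21.4 | 55.6 |
| grey | 1.50 | 20.5 | 54.9 |
| grey | 2.50 | 21.6 | 55.0 |
| grey | 4.00 | 21.3 | 55.2 |
| teal | 0.200 | 27.5 | 47.4 |
| teal | 0.667 | 36.5 | 38.6 |
| teal | 1.00 | 35.9 | 37.8 |
| teal | 1.50 | 36.3 | 37.8 |
| teal | 2.50 | 36.1 | 37.3 |
| teal | 3.00 | 36.6 | 37.5 |
| teal | 4.00 | 36.3 | 38.2 |
| amber | 0.333 | 9.4 | 71.5 |
| amber | 0.667 | 13.0 | 66.6 |
| amber | 1.00 | 13.7 | 65.7 |
| amber | 2.00 | 13.9 | 65.4 |
| amber | 4.00 | 13.8 | 65.1 |

(readings scatter by 0.3 percentage points)



- equivalents of incoming ligand to starting complex, everything else as given, that leave most complex with two exchanged at 4.0 h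
- the amount of complex with two exchanged then, in percent of the starting complex charged
- the amount of complex with two exchanged with the amounts as given

In each of the three runs the readings stop moving well before the last one, but they stop at different heights, so what I want to read is how the final height follows the charge. The grey run, with 0.70 equiv of incoming ligand, ends at 21.3 % complex with two exchanged, and the teal run, with 1.1 equiv at the same concentration, ends at 36.3 %. The difference in height over the difference in charge is 0.375, and this I call the dose yield Y, the rise in final complex with two exchanged, as a fraction of the starting complex charged, per equivalent of incoming ligand added, read between these two charges with the leaving ligand held at 2 equiv. Going back along Y from the grey run to the 0.500 equiv of this flask, I reckon 13.8 %, and the amber run, a separate measurement at 0.50 M with that same charge, reads 13.8 %. My line ends at the charge of the teal run, so I name no peak of my own.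

The forecast also gives 13.8 % for this flask, on the ground “so dilution has no effect”, and it puts most complex with two exchanged, 72 %, at 3 equiv.

The simulated flask gives 13.6 %, 0.2 percentage points below my reckoning, and with the charge of incoming ligand changed, most complex with two exchanged, 55.2 %, comes at 1.96 equiv.

    starting complex + incoming ligand ⇌ leaving ligand + complex with one exchanged (K = 3.13, k = 0.134 L mol⁻¹ min⁻¹)
    complex with one exchanged + incoming ligand ⇌ leaving ligand + complex with two exchanged (K = 13.0, k = 0.339 L mol⁻¹ min⁻¹)
    complex with two exchanged + incoming ligand ⇌ leaving ligand + complex with three exchanged (K = 27.8, k = 0.0274 L mol⁻¹ min⁻¹)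
    leaving ligand → by-product carried off (k = 0.237 min⁻¹)
    leaving ligand + complex with two exchanged → side product (k = 0.0184 L mol⁻¹ min⁻¹)

In this flask incoming ligand is the limiting reagent, with 0 % of it left against 66 % of the starting complex. The carrying off of leaving ligand is the main reason this flask holds 13.6 % of complex with two exchanged, since the same run without that loss holds 0.386 %. For the neighbouring flask with 0.850 equiv, Y gives 26.9 %, and that flask holds 27.1 %.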